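| flask | G | remark | time |
|---|---|---|---|
| blue | 0.40 M | the very flask that is asked about, followed so far |  |
| ochre | 0.20 M | run made earlier |  |
| flask | 0.40 M |  | 30 h |

| run | time / h | G / % | D / % |
|---|---|---|---|
| blue | 0.667 | 90.5 | 0.1 |
| blue | 1.33 | 86.6 | 1.2 |
| blue | 2.00 | 86.7 | 0.7 |
| blue | 2.50 | 85.5 | 0.3 |
| ochre | 5.00 | 70.0 | 2.9 |
| ochre | 10.0 | 68.3 | 4.5 |
| ochre | 15.0 | 67.5 | 6.4 |
| ochre | 20.0 | 66.3 | 6.7 |

(standard deviation of a reading: 0.5 percentage points)

- why nothing more happens at 30 h, or that something still does (for what has run out or reacted, a solid counts together with what of it has only dissolved) (it is still moving / all of G has reacted / forward and back rates have come level)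
- part of the G that has turned into other species by 30 h (what has only dissolved does not count)
- how much D there is at 30 h, in percent of the G charged
- how much E there is at 30 h, in percent of the G charged

- G is a solid; its amount is given per volume of the solution
- what was read earlier has a scatter of 0.5 percentage points, one standard deviation
- reactions considered so far: G <-> E; E -> Z; L <-> D; E <-> X; E <-> L
- at the start none of G is in solution
- what has only dissolved of G counts as not reacted
- what has gone from E into another species counts as reacted, even if it can come back
- the reaction counts as stopped when no species that holds the G changes by six tenths of a point or more over the second half of the time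
- E means what is dissolved; the solid is not counted in it

Easy one first: in what unit do two flasks with different charges compare? In molarity, not percent. Solid G still stands at 66.3% in the ochre run at 20.0 h, and G lost minus D is 54.0 mM there and 56.8 mM in the blue run at 2.50 h. So I take [D] from the ochre run for the flask.

How far along is the flask at 30 h? Count turnovers. In the ochre run, the second stretch of 5.00 h added 0.552 of what the first added, so the gap to the ceiling of [D] halves every 5.83 h. The turnover count, the time divided by this half-life, is 5.15. The ochre reading at 20.0 h then puts the ceiling at 14.8 mM. For the flask I reckon D at 3.59%, with a gain of 0.52 percentage points over the second half, under the mark the conditions set, so I call it stopped.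

But that half-life rests on two scattered readings? Yes. The readings at 10.0 h and 20.0 h give 9.69 h and a flask gain of 0.99 points. That longer half-life asks the ochre run for 0.91 points between its last two readings, mine asks 0.56 points, and they show 0.3 points. I keep mine, narrowly.

The forecast differs from me on the ending: it expects D to rise by about 0.7 point or more over the second half of the time, says "it is still moving" because “solid remains, so the system is still moving”, and gives D 4.2%, E 11.5% and conversion 6.5%.

The simulation gives forward and back rates have come level, D 3.49%, E 7.99% and conversion 9.19%.

    G ⇌ E, rate k1*(cs1 - [E]) while solid is left; crystals form when [E] > cs1 (solubility = 32.0 mM, k = 0.0540 min⁻¹)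
    E → Z (k = 1.30 × 10⁻⁵ min⁻¹)
    L ⇌ D (K = 0.810, k = 0.00180 min⁻¹)
    E ⇌ X (K = 0.140, k = 0.140 min⁻¹)
    E ⇌ L (K = 0.550, k = 0.570 min⁻¹)

In the flask, the dissolution of G had 83% of its turnover behind it by 3.00 h, when E stood at 7.86% and L at 4.32%. L then went on turning into D beside solid G at 83.4%, and D rose from 3.02% at 15.0 h to 3.49% at 30.0 h, a gain of 0.47 points against my 0.52 points. The neighbour charged with 1.6 M has the same 5.15 turnovers, so the ceiling gives it 0.899% of D, and it holds 0.872%.

The runs come from a simulation for substances that don't exist; the scatter is artificial.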